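Reckon X, the product, by what the solid J can feed into the solution during the run; the flask stands so:

    G ⇌ X (K1 = 4.6, k1 = 0.93 /h)
    G ⇌ Z (K2 = 2.9, k2 = 0.33 /h)
    G ⇌ Q (K3 = 2.3, k3 = 0.17 /h)
    J ⇌ G, rate k4*(cs4 - [G]) while solid is left; crystals form when [G] > cs4 (cs4 = 4.2 mM, k4 = 0.62 /h)
    G + E → G.E (k5 = 4.7 /M/h)

J 0.050 M; E 0.0150 M; time 4.0 h

- J is a solid; its amount is given per volume of the solution
- at the start none of J is in solution
- run time (flask): 4.0 h

- amber: doubling the solubility in step 4, all else as stated
- grey: doubling the dissolution coefficient of step 4, all else as stated

- amount of X at 4.0 h, in percent of the J charged
- the change that raises the amount of X at 4.0 h, in percent of the J charged most ("none" if none brings more than 2 percentage points) (amber / grey / none)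
- amount of X at 4.0 h, in percent of the J charged, after amber

Treat the solid as a source: with [G] near zero it delivers 2.60 mM/h, so define the emptying time 19.2 h, the time that full delivery needs to dissolve the whole charge of J. Hold it against the run: 4.0 h is shorter, so solid remains through the run, and the ratio of the two, 0.208, is the largest part of J that can dissolve. The step to X runs both ways, and the relaxation half-life of G with X, 0.612 h, is short against the run, so do not count on X keeping all it receives.

Split the feed by forward rates, taking the loss to G.E as pseudo-first-order: X gets 62.0% and G.E far less, 4.70%. My reckoning therefore puts X under 12.9% of J, lowered further as [G] rises, the feed sags and X runs back to G. Amber brings the emptying time to 9.60 h, still longer than the run, so expect twice the X. Grey reaches the same emptying time, but [G] then pulls harder on a faster feed, so expect less from it.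

The forecast gives 6.6% (from 6.2% to 7.1%), names amber, and gives 13.3% (from 12.5% to 14.1%) after it, holding “so solid remains throughout and no crystals form”. Its figure for the flask lies under my bound.

The simulation gives 6.65% for the flask and names amber, which gains 6.7 percentage points against 3.6 points for grey and reaches 13.3%. Read off from this, X is 0.319 of the ratio. Now take the neighbour flask with 0.013 M of J: its emptying time is 4.99 h, still longer than the run, its ratio is 0.801, and the same reading gives 25.6%. The neighbour flask gives 25.6%, with 43.4% of its J still solid.

(The numbers were drawn at random within sensible limits, and the outcome is calculated.)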